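## The problem

Compound 29 is an unsymmetrical dimer of two olivil-type units. Each unit is an oxolane (O1, C2–C5) with an aryl group at C2, CH2OH at C3, and both OH and an arylmethyl group at C4. The units are not fused. One biaryl bond joins C5 of the C2-aryl ring of unit 1 (ring B) to C5 of the benzyl ring of unit 2 (ring C); ring A (benzyl, unit 1) and ring D (C2-aryl, unit 2) are plain guaiacyl groups. Because the link is head-to-tail, the halves are constitutionally different, and the central B–C biaryl must carry two different side chains. Both halves have the same (2S,3R,4S) triad: C2-aryl trans to the C3 CH2OH, and C4–OH trans to that CH2OH (benzyl cis). On a five-membered ring each centre can direct its neighbour: C2 can place a C3 substituent anti, C3 can place a C4 oxygen anti, and C3 can in turn dictate C2 because the 2,3-trans ether is the more stable one. The fragile elements are the C2–O1 bonds (para-oxygenated benzylic ethers that ionise in acid and can be hydrogenolysed), the tertiary C4 alcohols, and four oxidisable phenols that must stay masked to the end. The enabling feature is that, with C5 raised to a carbonyl, each ring is a 5-aryl-3-benzylfuran-2(5H)-one whose C3=C4 alkene accepts a carbon nucleophile at C3 and becomes an enolate at C4, the two carbons that need a C1 unit and an oxygen on opposite faces.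

## Retrosynthesis

**Unmasking and ring re-closure.** Target 29 is traced to its tetrabenzyl ether 28 (four aryl O–CH2Ph bonds). The two O1–C2 bonds of 28 are then cut to give the open-chain octaol 27. A lactone carbonyl cannot be taken to the ether CH2 without Lewis acid/hydride conditions that also threaten C2–O1. Full reduction and re-closure by benzylic ionisation is therefore preferred: of the three hydroxyl groups that can reach the C2 cation, only C5–OH gives a five-membered ring. The forward step must close at oxygen faster than ring A or C closes at carbon, and must deliver the 2,3-trans ether.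

**Oxidation-level adjustments.** Octaol 27 comes from bis(hydroxymethyl lactone) 26 by reduction of the two lactone carbonyls. Compound 26 comes from bis(vinyl lactone) 25 by cleavage of the two vinyl C=C bonds. Vinyl is the hydroxymethyl synthon of choice: it transfers well from copper, it is small, and it is inert to the enolate oxidation.

**Key disconnection.** In 25 the two C3–vinyl bonds and the two C4–OH bonds are cut, giving bis(butenolide) 22 and vinylmagnesium bromide 3. Six of the ten stereocentre-bearing substituent bonds of the target are thereby removed in one operation. The precursor keeps only the two C2 centres. The forward reaction needs conjugate addition anti to the C2 aryl group and oxidation anti to the new vinyl group, twice, without deprotonating the acidic C2–H.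

**Butenolide rings.** The two C3=C4 alkenes of 22 are cut by ring-closing metathesis, giving tetraene bis-ester 21. This places the C2 stereocentre in an allylic alcohol and the benzyl group in an acrylic acid, both simple. Routes through aldol/lactonisation or selenoxide elimination would be longer and would expose the C2–H to base.

**Ester bonds and their order.** Bis-ester 21 is cut at the ring B ester into alcohol 17 and acid 20. Alcohol 17 comes from silyl ether 16, which is cut at the ring D ester into biaryl acid 12 and alcohol 15. The central piece carries one carbinol and one carboxyl, so they must be addressed in turn. A silyl ether and a methyl ester (in 11, the precursor of 12) differentiate them, and the base-free desilylation is placed after the first esterification.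

**Biaryl bond.** Biaryl 11 is cut between rings B and C into aryl bromide 6 (the nucleophile after bromine–lithium exchange, via borate 10) and aryl bromide 9. The coupling is placed before any 1-arylallyl ester exists, because zerovalent palladium would ionise such esters. It is also placed before any butenolide exists, because the coupling base would racemise C2.

**Monomers.** Silyl ether 6 comes from the resolved alcohol 5, obtained from racemate 4, which is made from aldehyde 2 and 3. Alcohol 15 comes likewise from racemate 14, made from O-benzylvanillin 13 and 3. Acrylate 9 comes from Meldrum's acid adduct 8 (from 2 and Meldrum's acid 7). Acid 20 comes from ester 19 and adduct 18 (from 13 and 7). Aldehyde 2 is the benzyl ether of 5-bromovanillin 1. Two aldehydes thus supply all four rings.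

## Roads not taken

**Alternative 1:** Twofold enol ether metathesis. The cut is at both C4=C5 bonds, leading back to bis-diene A1, in which each O1 is a vinyl ether and each C4 a 1,1-disubstituted alkene. Two ring closures would give bis(2,3-dihydrofuran) A2. Epoxidation of each enol ether anti to C3, followed by reduction at C5, would then install C4–OH.
- Merits: C5 is at the ether level from the start, so no lactone has to be reduced and C2–O1 is never broken. This is a real advantage over the chosen plan, which must re-form C2.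
- Weak points: vinyl ethers convert ruthenium alkylidenes into slow Fischer-type carbenes. Closing a trisubstituted cyclic enol ether from a 1,1-disubstituted alkene, twice in one molecule, usually calls for Mo(N-2,6-iPr2C6H3)(CHCMe2Ph)[OCMe(CF3)2]2, which tolerates little. A1 also needs O-vinylation of acid-labile benzylic alcohols and an anti C2/C3 pair made by separate acyclic control.
- Comparison: the chosen plan has to set against the shorter endgame a dependable acrylate metathesis and the fact that C3 and C4 both arise from one resolved centre.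

**Alternative 2:** Twofold chelate Ireland–Claisen rearrangement. The cut is at both C3–C4 bonds, leading back to bis[(Z)-allyl 2-benzyloxy-3-arylpropanoate] A3. Its bis(silyl ketene acetal) would rearrange to bis(α-benzyloxy-β-vinyl acid) A4, forming the C3–C4 bonds and both centres in each half.
- Merits: the most congested C–C bond is made intramolecularly, and the tertiary oxygen centre is set by C–C bond formation, not by oxidation. C5 (carboxyl) and the C3 side chain (vinyl) are differentiated, so the ring could be closed by displacement at C5 with retention at C2. On this point the alternative is better than the chosen plan.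
- Weak points: three independent factors must cooperate twice. These are the chelated enolate geometry at a fully substituted α-carbon, the Z-alkene geometry, and acyclic induction from the C2 silyloxy centre. The extra tertiary benzyl ethers must later be hydrogenolysed in competition with C2–O1.
- Comparison: the chosen plan offers cyclic stereocontrol, each centre directed by its ring neighbour, at the price of reopening the ring.

**Alternative 3:** Twofold quinone methide cycloetherification. The cut is at both O1–C2 bonds, leading back to seco dimer A5, in which C2 is a CH2 para to a free phenol. DDQ would generate two quinone methides, each trapped by the C5 hydroxyl, to give the target bis(benzyl ether) A6.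
- Merits: the precursor has two stereocentres fewer, C2 is set by C3 under the same trans preference, and the endgame is very short.
- Weak points: A5 has four benzylic CH2 groups on electron-rich rings, an ortho-aryl phenol and two benzyl ethers. The oxidant must choose two sites among these and must then spare the new para-hydroxybenzylic C2–H of A6. Without a C2 centre, the C3/C4 pair of A5 needs another source of absolute control.
- Comparison: the chosen plan uses the same C3-directed closure at C2, but from the alcohol oxidation level (27), where the site of ionisation is unambiguous, and its C2 centre serves as the control element for C3 and C4. In step count after the key step, Alternative 3 is the shorter.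

Key step: step 18

Remark: the biaryl axis has only two ortho substituents and is treated as freely rotating, so no axial element is controlled. In the discussion, ring atoms keep the oxolane numbering of the target (O1, C2 aryl, C3, C4, C5) in all intermediates.

## Route

Step 1
Reactants: 1 5-bromovanillin (3-bromo-4-hydroxy-5-methoxybenzaldehyde)
Product: 2 4-(benzyloxy)-3-bromo-5-methoxybenzaldehyde
Conditions: BnBr, K2CO3, DMF, 60 °C
Reagents that add atoms: benzyl bromide, BrCc1ccccc1
Why: Williamson etherification of the phenoxide; aldehyde and aryl bromide are inert, and the benzyl ether is the phenol mask carried to the last step.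

Step 2
Reactants: 2 4-(benzyloxy)-3-bromo-5-methoxybenzaldehyde; 3 vinylmagnesium bromide
Product: 4 rac-1-[4-(benzyloxy)-3-bromo-5-methoxyphenyl]prop-2-en-1-ol
Conditions: THF, −78 to 0 °C; H2O/NH4Cl
Reagents that add atoms: none
Why: Grignard 1,2-addition to a non-enolisable aryl aldehyde; halogen–magnesium exchange at the aryl bromide does not compete at this temperature.

Step 3
Reactants: 4 rac-1-[4-(benzyloxy)-3-bromo-5-methoxyphenyl]prop-2-en-1-ol
Product: 5 (1S)-1-[4-(benzyloxy)-3-bromo-5-methoxyphenyl]prop-2-en-1-ol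
Conditions: immobilised Candida antarctica lipase B, vinyl acetate, MTBE, 30 °C, stopped just past half conversion; chromatography
Reagents that add atoms: none
Why: Lipase-catalysed kinetic resolution; by the Kazlauskas rule (aryl large, vinyl medium) the (R)-alcohol is acylated and the (S)-alcohol, whose carbinol carbon becomes C2 of unit 1, is left. Neutral conditions avoid ionising the electron-rich allylic alcohol.

Step 4
Reactants: 5 (1S)-1-[4-(benzyloxy)-3-bromo-5-methoxyphenyl]prop-2-en-1-ol
Product: 6 tert-butyl{[(1S)-1-(4-(benzyloxy)-3-bromo-5-methoxyphenyl)prop-2-en-1-yl]oxy}dimethylsilane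
Conditions: TBSCl, imidazole, DMF, 0 °C to rt
Reagents that add atoms: tert-butyldimethylsilyl chloride, CC(C)(C)[Si](C)(C)Cl
Why: Standard silylation without C–O cleavage; the silyl ether survives the organolithium, the coupling and the saponification and is later removed by fluoride.

Step 5
Reactants: 2 4-(benzyloxy)-3-bromo-5-methoxybenzaldehyde; 7 Meldrum's acid (2,2-dimethyl-1,3-dioxane-4,6-dione)
Product: 8 5-[4-(benzyloxy)-3-bromo-5-methoxybenzyl]-2,2-dimethyl-1,3-dioxane-4,6-dione
Conditions: Hantzsch ester, L-proline (cat.), EtOH, rt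
Reagents that add atoms: none
Why: Organocatalytic reductive Knoevenagel alkylation: the proline-catalysed condensation product is reduced in situ by hydride transfer from the dihydropyridine, which stops at the monoalkylated Meldrum's acid.

Step 6
Reactants: 8 5-[4-(benzyloxy)-3-bromo-5-methoxybenzyl]-2,2-dimethyl-1,3-dioxane-4,6-dione
Product: 9 methyl 2-[4-(benzyloxy)-3-bromo-5-methoxybenzyl]prop-2-enoate
Conditions: CH2=NMe2+ I−, MeOH, 65 °C
Reagents that add atoms: N,N-dimethylmethyleneiminium iodide (Eschenmoser's salt), C=[N+](C)C.[I-]; methanol, CO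
Why: Mannich reaction at C5 of the Meldrum's acid, methanolysis of the dioxanedione with loss of acetone, then decarboxylative elimination of dimethylamine; an established route from 5-monosubstituted Meldrum's acids to 2-substituted acrylates.

Step 7
Reactants: 6 tert-butyl{[(1S)-1-(4-(benzyloxy)-3-bromo-5-methoxyphenyl)prop-2-en-1-yl]oxy}dimethylsilane; 9 methyl 2-[4-(benzyloxy)-3-bromo-5-methoxybenzyl]prop-2-enoate
Product: 11 methyl 2-({2,2'-bis(benzyloxy)-3,3'-dimethoxy-5'-[(1S)-1-(tert-butyldimethylsilyloxy)prop-2-en-1-yl]biphenyl-5-yl}methyl)prop-2-enoate, via lithium aryltriisopropoxyborate 10 (not isolated)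
Conditions: 6, B(OiPr)3, n-BuLi, THF/toluene, −78 °C; then 9, Pd(OAc)2 (cat.), SPhos, aq. K3PO4, 40 °C
Reagents that add atoms: none
Why: Bromine–lithium exchange with in situ borate trapping gives 10, which is used directly in a Suzuki–Miyaura coupling. The dialkylbiarylphosphine allows the di-ortho-alkoxy biaryl to form at 40 °C, where the silyl ether, the terminal alkene and the 1,1-disubstituted acrylate (slow in Heck insertion) are spectators.

Step 8
Reactants: 11 methyl 2-({2,2'-bis(benzyloxy)-3,3'-dimethoxy-5'-[(1S)-1-(tert-butyldimethylsilyloxy)prop-2-en-1-yl]biphenyl-5-yl}methyl)prop-2-enoate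
Product: 12 2-({2,2'-bis(benzyloxy)-3,3'-dimethoxy-5'-[(1S)-1-(tert-butyldimethylsilyloxy)prop-2-en-1-yl]biphenyl-5-yl}methyl)prop-2-enoic acid
Conditions: LiOH, THF/H2O, rt; 1 M HCl to pH 4, 0 °C
Reagents that add atoms: lithium hydroxide, [Li+].[OH-]
Why: Saponification of an unhindered methyl ester; no alcohol cosolvent is used, so alkoxide cannot add to the acrylate, and the brief mildly acidic work-up leaves the secondary silyl ether intact.

Step 9
Reactants: 13 4-(benzyloxy)-3-methoxybenzaldehyde (O-benzylvanillin); 3 vinylmagnesium bromide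
Product: 14 rac-1-[4-(benzyloxy)-3-methoxyphenyl]prop-2-en-1-ol
Conditions: THF, −78 to 0 °C; H2O/NH4Cl
Reagents that add atoms: none
Why: Grignard 1,2-addition, as in step 2.

Step 10
Reactants: 14 rac-1-[4-(benzyloxy)-3-methoxyphenyl]prop-2-en-1-ol
Product: 15 (1S)-1-[4-(benzyloxy)-3-methoxyphenyl]prop-2-en-1-ol
Conditions: immobilised Candida antarctica lipase B, vinyl acetate, MTBE, 30 °C, stopped just past half conversion; chromatography
Reagents that add atoms: none
Why: Lipase kinetic resolution as in step 3; the unreacted (S)-alcohol supplies C2 of unit 2.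

Step 11
Reactants: 12 2-({2,2'-bis(benzyloxy)-3,3'-dimethoxy-5'-[(1S)-1-(tert-butyldimethylsilyloxy)prop-2-en-1-yl]biphenyl-5-yl}methyl)prop-2-enoic acid; 15 (1S)-1-[4-(benzyloxy)-3-methoxyphenyl]prop-2-en-1-ol
Product: 16 (1S)-1-[4-(benzyloxy)-3-methoxyphenyl]prop-2-en-1-yl 2-({2,2'-bis(benzyloxy)-3,3'-dimethoxy-5'-[(1S)-1-(tert-butyldimethylsilyloxy)prop-2-en-1-yl]biphenyl-5-yl}methyl)prop-2-enoate
Conditions: DCC, DMAP (cat.), CH2Cl2, 0 °C to rt
Reagents that add atoms: none
Why: Steglich esterification; the alcohol is acylated at oxygen, so the carbinol C–O bond and its configuration are untouched, and the neutral cold conditions avoid ionising the 1-arylallyl system.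

Step 12
Reactants: 16 (1S)-1-[4-(benzyloxy)-3-methoxyphenyl]prop-2-en-1-yl 2-({2,2'-bis(benzyloxy)-3,3'-dimethoxy-5'-[(1S)-1-(tert-butyldimethylsilyloxy)prop-2-en-1-yl]biphenyl-5-yl}methyl)prop-2-enoate
Product: 17 (1S)-1-[4-(benzyloxy)-3-methoxyphenyl]prop-2-en-1-yl 2-({2,2'-bis(benzyloxy)-5'-[(1S)-1-hydroxyprop-2-en-1-yl]-3,3'-dimethoxybiphenyl-5-yl}methyl)prop-2-enoate
Conditions: Bu4NF, AcOH, THF, 0 °C to rt
Reagents that add atoms: none
Why: Fluoride desilylation buffered with acetic acid, so that neither the allylic ester nor the acrylate sees free alkoxide or hydroxide.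

Step 13
Reactants: 13 4-(benzyloxy)-3-methoxybenzaldehyde; 7 Meldrum's acid
Product: 18 5-[4-(benzyloxy)-3-methoxybenzyl]-2,2-dimethyl-1,3-dioxane-4,6-dione
Conditions: Hantzsch ester, L-proline (cat.), EtOH, rt
Reagents that add atoms: none
Why: Reductive Knoevenagel alkylation, as in step 5.

Step 14
Reactants: 18 5-[4-(benzyloxy)-3-methoxybenzyl]-2,2-dimethyl-1,3-dioxane-4,6-dione
Product: 19 methyl 2-[4-(benzyloxy)-3-methoxybenzyl]prop-2-enoate
Conditions: CH2=NMe2+ I−, MeOH, 65 °C
Reagents that add atoms: N,N-dimethylmethyleneiminium iodide (Eschenmoser's salt), C=[N+](C)C.[I-]; methanol, CO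
Why: Mannich methylenation, methanolysis and decarboxylative elimination, as in step 6.

Step 15
Reactants: 19 methyl 2-[4-(benzyloxy)-3-methoxybenzyl]prop-2-enoate
Product: 20 2-[4-(benzyloxy)-3-methoxybenzyl]prop-2-enoic acid
Conditions: LiOH, THF/H2O, rt; 1 M HCl
Reagents that add atoms: lithium hydroxide, [Li+].[OH-]
Why: Saponification, as in step 8.

Step 16
Reactants: 17 (1S)-1-[4-(benzyloxy)-3-methoxyphenyl]prop-2-en-1-yl 2-({2,2'-bis(benzyloxy)-5'-[(1S)-1-hydroxyprop-2-en-1-yl]-3,3'-dimethoxybiphenyl-5-yl}methyl)prop-2-enoate; 20 2-[4-(benzyloxy)-3-methoxybenzyl]prop-2-enoic acid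
Product: 21 (1S)-1-[4-(benzyloxy)-3-methoxyphenyl]prop-2-en-1-yl 2-({2,2'-bis(benzyloxy)-3,3'-dimethoxy-5'-[(1S)-1-({2-[4-(benzyloxy)-3-methoxybenzyl]prop-2-enoyl}oxy)prop-2-en-1-yl]biphenyl-5-yl}methyl)prop-2-enoate
Conditions: DCC, DMAP (cat.), CH2Cl2, 0 °C to rt
Reagents that add atoms: none
Why: Second Steglich esterification, again with retention at the carbinol carbon; it completes the tetraene that holds both diene pairs.

Step 17
Reactants: 21 the bis(1-arylallyl 2-benzylacrylate) tetraene
Product: 22 bis(butenolide): 2,2'-bis(benzyloxy)-3,3'-dimethoxybiphenyl carrying at C5' a (5S)-3-[4-(benzyloxy)-3-methoxybenzyl]-2-oxo-2,5-dihydrofuran-5-yl group (unit 1) and at C5 a {(5S)-5-[4-(benzyloxy)-3-methoxyphenyl]-2-oxo-2,5-dihydrofuran-3-yl}methyl group (unit 2)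
Conditions: second-generation Grubbs catalyst RuCl2(=CHPh)(H2IMes)(PCy3), 1,4-benzoquinone (cat.), toluene (high dilution), 80 °C
Reagents that add atoms: none
Why: Twofold ring-closing metathesis of allyl 2-substituted acrylates to 3-substituted butenolides. The catalyst loads on each terminal allylic alkene and closes onto the neighbouring acrylate (five-membered ring, ethene lost). The C2 stereocentres are not involved, and benzoquinone suppresses ruthenium hydride isomerisation.

Step 18
Reactants: 22 bis(butenolide); 3 vinylmagnesium bromide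
Product: 25 bis(α-hydroxy-β-vinyl lactone): the biphenyl core of 22 carrying at C5' a (3S,4R,5S)-3-[4-(benzyloxy)-3-methoxybenzyl]-3-hydroxy-2-oxo-4-vinyloxolan-5-yl group and at C5 a {(3S,4R,5S)-5-[4-(benzyloxy)-3-methoxyphenyl]-3-hydroxy-2-oxo-4-vinyloxolan-3-yl}methyl group, via bis(silyl ketene acetal) 23 (not isolated), via bis(α-trimethylsilyloxy lactone) 24 (not isolated)
Conditions: CH2=CHMgBr, CuBr·SMe2, Me3SiCl, THF, −78 °C; pentane, filtration, evaporation; DMDO, acetone/CH2Cl2, −78 to −20 °C; aq. citric acid, THF, rt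
Reagents that add atoms: dimethyldioxirane, CC1(C)OO1
Why: The homocuprate (CH2=CH)2CuMgBr, formed from 3 and CuBr·SMe2, adds to C3 of each butenolide by π-complexation, oxidative addition and reductive elimination, and Me3SiCl captures each enolate as the silyl ketene acetal 23 as it forms; this is the Me3SiCl-accelerated, trans-selective cuprate addition known for 5-substituted furan-2(5H)-ones. DMDO then epoxidises the electron-rich C4=C5 bond of 23, and the silyloxy epoxide opens with silyl shift to 24 (Rubottom oxidation), which citric acid desilylates to 25. No ring is closed; two C3–vinyl bonds and two C4–O bonds are made. C3 is controlled by C2: the vinyl group enters the planar butenolide on the face opposite the C2 aryl group, giving the 2,3-trans relation. C4 is controlled by the new C3 centre: the oxidant approaches the ketene acetal anti to the adjacent vinyl group, so OH ends trans and benzyl cis to it, the sense known from hydroxylation of α-benzyl-β-substituted butyrolactone enolates. The chemoselectivity needed is 1,4-addition over removal of the acidic C2–H; it should be secured by a soft, weakly basic cuprate with no free Grignard reagent, by −78 °C and by in situ silylation, which removes the basic enolate. DMDO must react with the ketene acetal and not with the alkoxyarenes or the new vinyl groups; the ketene acetal is by far the most nucleophilic alkene present, and Me2S is evaporated before the oxidant is added. The two halves are electronically insulated, so each should react independently with the same sense of induction.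

Step 19
Reactants: 25 bis(α-hydroxy-β-vinyl lactone)
Product: 26 bis(hydroxymethyl lactone): as 25 with each vinyl group replaced by CH2OH, both lactones (3S,4R,5S)
Conditions: O3, CH2Cl2/MeOH, −78 °C, Sudan Red 7B end-point; NaBH4, −78 to 0 °C
Reagents that add atoms: ozone, [O-][O+]=O
Why: Ozonolysis with reductive work-up; the monosubstituted alkenes react far faster than the alkoxyarenes, and the dye marks the end-point. Borohydride reduces the peroxidic intermediates straight to the alcohols, so no free β-acyloxy aldehyde persists to epimerise at C3 or eliminate; any partial lactone reduction converges in step 20.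

Step 20
Reactants: 26 bis(hydroxymethyl lactone)
Product: 27 octaol: 2,2'-bis(benzyloxy)-3,3'-dimethoxybiphenyl carrying at C5' a (1S,2R,3S)-3-[4-(benzyloxy)-3-methoxybenzyl]-1,3,4-trihydroxy-2-(hydroxymethyl)butyl group and at C5 a (2S,3R,4S)-4-[4-(benzyloxy)-3-methoxyphenyl]-2,4-dihydroxy-2,3-bis(hydroxymethyl)butyl group
Conditions: LiAlH4, THF, 0 °C to rt; Rochelle salt work-up
Reagents that add atoms: none
Why: Hydride reduction of both lactones to the 1,4-diols; aryl benzyl ethers and the three stereocentres of each half are untouched.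

Step 21
Reactants: 27 octaol
Product: 28 tetra-O-benzyl ether of the target: both oxolanes (2S,3R,4S), all four phenols as benzyl ethers
Conditions: (±)-camphor-10-sulfonic acid (cat.), CH2Cl2/THF, 0 °C to rt
Reagents that add atoms: none
Why: Acid-catalysed benzylic SN1 cycloetherification: each para-benzyloxy-stabilised C2 cation is captured 5-exo by the C5 hydroxyl, the only hydroxyl that gives a five-membered ring (C3–CH2OH and C4–OH would give oxetanes). C2 is re-formed under control of C3, the aryl group settling trans to the C3 CH2OH and to the C4 benzyl group, and a cis isomer can re-ionise and correct itself.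

Step 22
Reactants: 28 tetra-O-benzyl ether of the target
Product: 29 CNP0269573.1 (target)
Conditions: H2 (1 atm), Pd/C, EtOAc/EtOH, rt, stopped at full debenzylation
Reagents that add atoms: none
Why: Hydrogenolysis of four aryl benzyl ethers, which cleave much faster than the dialkyl benzylic C2–O1 bonds under neutral conditions; no stereocentre is touched.

## Compound list

1 | 5-bromovanillin | COc1cc(C=O)cc(Br)c1O | starting material
2 | 4-(benzyloxy)-3-bromo-5-methoxybenzaldehyde | COc1cc(C=O)cc(Br)c1OCc1ccccc1 | intermediate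
3 | vinylmagnesium bromide | C=C[Mg]Br | starting material
4 | rac-1-[4-(benzyloxy)-3-bromo-5-methoxyphenyl]prop-2-en-1-ol | COc1cc(C(O)C=C)cc(Br)c1OCc1ccccc1 | intermediate
5 | (1S)-1-[4-(benzyloxy)-3-bromo-5-methoxyphenyl]prop-2-en-1-ol | COc1cc([C@@H](O)C=C)cc(Br)c1OCc1ccccc1 | intermediate
6 | tert-butyl{[(1S)-1-(4-(benzyloxy)-3-bromo-5-methoxyphenyl)prop-2-en-1-yl]oxy}dimethylsilane | COc1cc([C@@H](O[Si](C)(C)C(C)(C)C)C=C)cc(Br)c1OCc1ccccc1 | intermediate
7 | Meldrum's acid | CC1(C)OC(=O)CC(=O)O1 | starting material
8 | 5-[4-(benzyloxy)-3-bromo-5-methoxybenzyl]-2,2-dimethyl-1,3-dioxane-4,6-dione | COc1cc(CC2C(=O)OC(C)(C)OC2=O)cc(Br)c1OCc1ccccc1 | intermediate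
9 | methyl 2-[4-(benzyloxy)-3-bromo-5-methoxybenzyl]prop-2-enoate | COC(=O)C(=C)Cc1cc(Br)c(OCc2ccccc2)c(OC)c1 | intermediate
10 | lithium {2-(benzyloxy)-3-methoxy-5-[(1S)-1-(tert-butyldimethylsilyloxy)prop-2-en-1-yl]phenyl}triisopropoxyborate | [Li+].CC(C)O[B-](OC(C)C)(OC(C)C)c1cc([C@@H](O[Si](C)(C)C(C)(C)C)C=C)cc(OC)c1OCc1ccccc1 | intermediate
11 | methyl 2-({2,2'-bis(benzyloxy)-3,3'-dimethoxy-5'-[(1S)-1-(tert-butyldimethylsilyloxy)prop-2-en-1-yl]biphenyl-5-yl}methyl)prop-2-enoate | COC(=O)C(=C)Cc1cc(OC)c(OCc2ccccc2)c(c1)-c1cc([C@@H](O[Si](C)(C)C(C)(C)C)C=C)cc(OC)c1OCc1ccccc1 | intermediate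
12 | 2-({2,2'-bis(benzyloxy)-3,3'-dimethoxy-5'-[(1S)-1-(tert-butyldimethylsilyloxy)prop-2-en-1-yl]biphenyl-5-yl}methyl)prop-2-enoic acid | OC(=O)C(=C)Cc1cc(OC)c(OCc2ccccc2)c(c1)-c1cc([C@@H](O[Si](C)(C)C(C)(C)C)C=C)cc(OC)c1OCc1ccccc1 | intermediate
13 | 4-(benzyloxy)-3-methoxybenzaldehyde (O-benzylvanillin) | COc1cc(C=O)ccc1OCc1ccccc1 | starting material
14 | rac-1-[4-(benzyloxy)-3-methoxyphenyl]prop-2-en-1-ol | COc1cc(C(O)C=C)ccc1OCc1ccccc1 | intermediate
15 | (1S)-1-[4-(benzyloxy)-3-methoxyphenyl]prop-2-en-1-ol | COc1cc([C@@H](O)C=C)ccc1OCc1ccccc1 | intermediate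
16 | ring D ester of acid 12 with alcohol 15, ring B carbinol as silyl ether | COc1cc([C@@H](OC(=O)C(=C)Cc2cc(OC)c(OCc3ccccc3)c(c2)-c2cc([C@@H](O[Si](C)(C)C(C)(C)C)C=C)cc(OC)c2OCc2ccccc2)C=C)ccc1OCc1ccccc1 | intermediate
17 | ring D ester with free (S)-carbinol on ring B | COc1cc([C@@H](OC(=O)C(=C)Cc2cc(OC)c(OCc3ccccc3)c(c2)-c2cc([C@@H](O)C=C)cc(OC)c2OCc2ccccc2)C=C)ccc1OCc1ccccc1 | intermediate
18 | 5-[4-(benzyloxy)-3-methoxybenzyl]-2,2-dimethyl-1,3-dioxane-4,6-dione | COc1cc(CC2C(=O)OC(C)(C)OC2=O)ccc1OCc1ccccc1 | intermediate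
19 | methyl 2-[4-(benzyloxy)-3-methoxybenzyl]prop-2-enoate | COC(=O)C(=C)Cc1ccc(OCc2ccccc2)c(OC)c1 | intermediate
20 | 2-[4-(benzyloxy)-3-methoxybenzyl]prop-2-enoic acid | OC(=O)C(=C)Cc1ccc(OCc2ccccc2)c(OC)c1 | intermediate
21 | bis(1-arylallyl 2-benzylacrylate) tetraene, both carbinol carbons S | COc1cc([C@@H](OC(=O)C(=C)Cc2cc(OC)c(OCc3ccccc3)c(c2)-c2cc([C@@H](OC(=O)C(=C)Cc3ccc(OCc4ccccc4)c(OC)c3)C=C)cc(OC)c2OCc2ccccc2)C=C)ccc1OCc1ccccc1 | intermediate
22 | biaryl-linked bis[(5S)-5-aryl-3-benzylfuran-2(5H)-one] | COc1cc(CC2=C[C@@H](c3cc(OC)c(OCc4ccccc4)c(-c4cc(CC5=C[C@@H](c6ccc(OCc7ccccc7)c(OC)c6)OC5=O)cc(OC)c4OCc4ccccc4)c3)OC2=O)ccc1OCc1ccccc1 | intermediate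
23 | bis[(4S,5S)-5-aryl-3-benzyl-2-(trimethylsilyloxy)-4-vinyl-4,5-dihydrofuran], vinyl trans to aryl | COc1cc(CC2=C(O[Si](C)(C)C)O[C@H](c3cc(OC)c(OCc4ccccc4)c(-c4cc(CC5=C(O[Si](C)(C)C)O[C@H](c6ccc(OCc7ccccc7)c(OC)c6)[C@H]5C=C)cc(OC)c4OCc4ccccc4)c3)[C@H]2C=C)ccc1OCc1ccccc1 | intermediate
24 | bis[(3S,4R,5S)-5-aryl-3-benzyl-3-(trimethylsilyloxy)-4-vinyloxolan-2-one] | COc1cc(C[C@@]2(O[Si](C)(C)C)C(=O)O[C@H](c3cc(OC)c(OCc4ccccc4)c(-c4cc(C[C@@]5(O[Si](C)(C)C)C(=O)O[C@H](c6ccc(OCc7ccccc7)c(OC)c6)[C@H]5C=C)cc(OC)c4OCc4ccccc4)c3)[C@H]2C=C)ccc1OCc1ccccc1 | intermediate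
25 | bis[(3S,4R,5S)-5-aryl-3-benzyl-3-hydroxy-4-vinyloxolan-2-one] | COc1cc(C[C@@]2(O)C(=O)O[C@H](c3cc(OC)c(OCc4ccccc4)c(-c4cc(C[C@@]5(O)C(=O)O[C@H](c6ccc(OCc7ccccc7)c(OC)c6)[C@H]5C=C)cc(OC)c4OCc4ccccc4)c3)[C@H]2C=C)ccc1OCc1ccccc1 | intermediate
26 | bis[(3S,4R,5S)-5-aryl-3-benzyl-3-hydroxy-4-(hydroxymethyl)oxolan-2-one] | COc1cc(C[C@@]2(O)C(=O)O[C@H](c3cc(OC)c(OCc4ccccc4)c(-c4cc(C[C@@]5(O)C(=O)O[C@H](c6ccc(OCc7ccccc7)c(OC)c6)[C@H]5CO)cc(OC)c4OCc4ccccc4)c3)[C@H]2CO)ccc1OCc1ccccc1 | intermediate
27 | open-chain octaol, each half a (1S,2R,3S)-1-aryl-3-(arylmethyl)-2-(hydroxymethyl)butane-1,3,4-triol | COc1cc(C[C@@](O)(CO)[C@H](CO)[C@H](O)c2cc(OC)c(OCc3ccccc3)c(-c3cc(C[C@@](O)(CO)[C@H](CO)[C@H](O)c4ccc(OCc5ccccc5)c(OC)c4)cc(OC)c3OCc3ccccc3)c2)ccc1OCc1ccccc1 | intermediate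
28 | tetra-O-benzyl ether of the target, both oxolanes (2S,3R,4S) | COc1cc(C[C@@]2(O)CO[C@H](c3cc(OC)c(OCc4ccccc4)c(-c4cc(C[C@@]5(O)CO[C@H](c6ccc(OCc7ccccc7)c(OC)c6)[C@H]5CO)cc(OC)c4OCc4ccccc4)c3)[C@H]2CO)ccc1OCc1ccccc1 | intermediate
29 | CNP0269573.1, both oxolanes (2S,3R,4S) | COc1cc(C[C@@]2(O)CO[C@H](c3cc(OC)c(O)c(-c4cc(C[C@@]5(O)CO[C@H](c6ccc(O)c(OC)c6)[C@H]5CO)cc(OC)c4O)c3)[C@H]2CO)ccc1O | target

## Step count and least certain steps

Total: 22 steps. Longest linear sequence: 15 steps (1, 2, 3, 4, 7, 8, 11, 12, 16, 17, 18, 19, 20, 21, 22).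

**Step 18 (key step).** Three processes may intervene. Removal of the acidic C2 proton may compete with conjugate addition and erode configurational purity through an achiral silyloxyfuran. Addition may be incomplete at one of the two rings. Facial selectivity in the oxidation may be poor, because the C2 aryl group lies on the face the oxidant must use. The fallback separates the two events. It sets out from 22: the same cuprate addition is worked up hydrolytically to the bis(3-benzyl-4-vinyl lactone) F1, a mixture of epimers at the benzyl-bearing carbon. F1 is then enolised with KN(SiMe3)2 in THF at −78 °C and hydroxylated with 2-(phenylsulfonyl)-3-phenyloxaziridine, a bulkier oxidant acting on a discrete potassium enolate. The fallback returns to the route at 25.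

**Step 21.** Carbon may capture the C2 cation in place of oxygen (Friedel–Crafts closure by ring A para to its methoxy group, giving an aryltetralin). The cis ether may form, or the tertiary alcohol may be lost, if the acid is too strong or the time too long. The fallback avoids ionisation at C2 altogether. It sets out from 25: iBu2AlH at −78 °C gives the bis(lactol) F5, and Et3SiH/BF3·OEt2 at −78 °C reduces the oxocarbenium ions to the bis(vinyl oxolane) F6 with C2 untouched. Ozonolysis with NaBH4 work-up of F6 then returns to the route at 28.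

**Step 17.** Ring closure onto a 1,1-disubstituted acrylate is slow. In a tetraene, cross-metathesis between the two halves and ionisation or 1,3-transposition of the electron-rich allylic esters may compete at 80 °C. The fallback closes one ring at a time. It sets out from 16: metathesis of its single diene pair gives the mono-butenolide silyl ether F2. Non-basic desilylation with HF·pyridine gives the alcohol F3, and DCC/DMAP esterification with 20 gives the butenolide acrylate F4. A second, now single, ring closure returns to the route at 22.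

**Step 19.** Ozone may over-oxidise the four dialkoxyarenes if the end-point is missed. The fallback sets out from 25 and uses OsO4 (cat.)/NaIO4/2,6-lutidine in dioxane–water. This gives the bis(aldehyde) F7, which is reduced at once with NaBH4 at low temperature, before epimerisation at C3 or β-elimination can occur. It returns to the route at 26.

**Step 22.** Once each para-phenol is free, the C2–O1 bond is a para-hydroxybenzyl ether, and over-reduction on palladium may open the ring. The fallback inverts the order. It sets out from 27: hydrogenolysis over Pd/C in EtOAc, where the benzylic C2 oxygen is a free secondary alcohol that cleaves far more slowly than an aryl benzyl ether, gives the deprotected open-chain compound F8. Mild acid (camphorsulfonic acid, THF) then closes both rings through para-quinone methide-type cations with no palladium present, returning to the route at 29.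

## Further compounds

F1 | step 18 | bis[(4S,5S)-5-aryl-3-benzyl-4-vinyloxolan-2-one], benzylated phenols, epimer mixture at C3 of each lactone | COc1cc(CC2C(=O)O[C@H](c3cc(OC)c(OCc4ccccc4)c(-c4cc(CC5C(=O)O[C@H](c6ccc(OCc7ccccc7)c(OC)c6)[C@H]5C=C)cc(OC)c4OCc4ccccc4)c3)[C@H]2C=C)ccc1OCc1ccccc1
F2 | step 17 | mono-butenolide (unit 2 closed, 5S) with ring B (S)-carbinol as tert-butyldimethylsilyl ether | C=C[C@H](O[Si](C)(C)C(C)(C)C)c1cc(OC)c(OCc2ccccc2)c(c1)-c1cc(CC2=C[C@@H](c3ccc(OCc4ccccc4)c(OC)c3)OC2=O)cc(OC)c1OCc1ccccc1
F3 | step 17 | mono-butenolide (unit 2 closed, 5S) with free ring B (S)-carbinol | C=C[C@H](O)c1cc(OC)c(OCc2ccccc2)c(c1)-c1cc(CC2=C[C@@H](c3ccc(OCc4ccccc4)c(OC)c3)OC2=O)cc(OC)c1OCc1ccccc1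
F4 | step 17 | mono-butenolide (unit 2 closed) whose ring B (S)-carbinol is esterified with acid 20 | C=C[C@H](OC(=O)C(=C)Cc1ccc(OCc2ccccc2)c(OC)c1)c1cc(OC)c(OCc2ccccc2)c(c1)-c1cc(CC2=C[C@@H](c3ccc(OCc4ccccc4)c(OC)c3)OC2=O)cc(OC)c1OCc1ccccc1
F5 | step 21 | bis(lactol) of 25 (each lactone C=O reduced to CH(OH), anomers) | COc1cc(C[C@@]2(O)C(O)O[C@H](c3cc(OC)c(OCc4ccccc4)c(-c4cc(C[C@@]5(O)C(O)O[C@H](c6ccc(OCc7ccccc7)c(OC)c6)[C@H]5C=C)cc(OC)c4OCc4ccccc4)c3)[C@H]2C=C)ccc1OCc1ccccc1
F6 | step 21 | bis[(2S,3R,4S)-2-aryl-4-benzyl-4-hydroxy-3-vinyloxolane], benzylated phenols | COc1cc(C[C@@]2(O)CO[C@H](c3cc(OC)c(OCc4ccccc4)c(-c4cc(C[C@@]5(O)CO[C@H](c6ccc(OCc7ccccc7)c(OC)c6)[C@H]5C=C)cc(OC)c4OCc4ccccc4)c3)[C@H]2C=C)ccc1OCc1ccccc1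
F7 | step 19 | bis(aldehyde): 25 with each vinyl group replaced by CHO | COc1cc(C[C@@]2(O)C(=O)O[C@H](c3cc(OC)c(OCc4ccccc4)c(-c4cc(C[C@@]5(O)C(=O)O[C@H](c6ccc(OCc7ccccc7)c(OC)c6)[C@H]5C=O)cc(OC)c4OCc4ccccc4)c3)[C@H]2C=O)ccc1OCc1ccccc1
F8 | step 22 | open-chain octaol 27 with all four phenols free | COc1cc(C[C@@](O)(CO)[C@H](CO)[C@H](O)c2cc(OC)c(O)c(-c3cc(C[C@@](O)(CO)[C@H](CO)[C@H](O)c4ccc(O)c(OC)c4)cc(OC)c3O)c2)ccc1O
A1 | alternative 1 | bis-diene with O-vinyl ethers at both C2 oxygens and 1,1-disubstituted alkenes at both C4 | COc1cc(CC(=C)[C@H](CO[Si](C)(C)C(C)(C)C)[C@H](OC=C)c2cc(OC)c(OCc3ccccc3)c(-c3cc(CC(=C)[C@H](CO[Si](C)(C)C(C)(C)C)[C@H](OC=C)c4ccc(OCc5ccccc5)c(OC)c4)cc(OC)c3OCc3ccccc3)c2)ccc1OCc1ccccc1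
A2 | alternative 1 | bis(2-aryl-4-benzyl-2,3-dihydrofuran) with silylated C3 hydroxymethyl groups | COc1cc(CC2=CO[C@H](c3cc(OC)c(OCc4ccccc4)c(-c4cc(CC5=CO[C@H](c6ccc(OCc7ccccc7)c(OC)c6)[C@H]5CO[Si](C)(C)C(C)(C)C)cc(OC)c4OCc4ccccc4)c3)[C@H]2CO[Si](C)(C)C(C)(C)C)ccc1OCc1ccccc1
A3 | alternative 2 | biaryl-linked bis[(Z)-4-aryl-4-silyloxybut-2-enyl 2-benzyloxy-3-arylpropanoate] | COc1cc(CC(OCc2ccccc2)C(=O)OC/C=C\[C@H](O[Si](C)(C)C(C)(C)C)c2cc(OC)c(OCc3ccccc3)c(-c3cc(CC(OCc4ccccc4)C(=O)OC/C=C\[C@H](O[Si](C)(C)C(C)(C)C)c4ccc(OCc5ccccc5)c(OC)c4)cc(OC)c3OCc3ccccc3)c2)ccc1OCc1ccccc1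
A4 | alternative 2 | bis(α-benzyloxy-β-vinyl acid) | COc1cc(C[C@@](OCc2ccccc2)(C(=O)O)[C@H](C=C)[C@H](O[Si](C)(C)C(C)(C)C)c2cc(OC)c(OCc3ccccc3)c(-c3cc(C[C@@](OCc4ccccc4)(C(=O)O)[C@H](C=C)[C@H](O[Si](C)(C)C(C)(C)C)c4ccc(OCc5ccccc5)c(OC)c4)cc(OC)c3OCc3ccccc3)c2)ccc1OCc1ccccc1
A5 | alternative 3 | seco dimer with C2 as CH2, free phenols on rings B and D, benzyl ethers on rings A and C | COc1cc(C[C@@](O)(CO)[C@H](CO)Cc2cc(OC)c(O)c(-c3cc(C[C@@](O)(CO)[C@H](CO)Cc4ccc(O)c(OC)c4)cc(OC)c3OCc3ccccc3)c2)ccc1OCc1ccccc1
A6 | alternative 3 | target bis(benzyl ether), benzyl on the phenols of rings A and C | COc1cc(C[C@@]2(O)CO[C@H](c3cc(OC)c(O)c(-c4cc(C[C@@]5(O)CO[C@H](c6ccc(O)c(OC)c6)[C@H]5CO)cc(OC)c4OCc4ccccc4)c3)[C@H]2CO)ccc1OCc1ccccc1
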